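**Retrosynthetic overview**
- The target comes from a 4-methylidene-oxolan-3-ol by hydrogenation on the face that carries the C3–OH, together with O-debenzylation. C4 is set last, on a ring whose other face is blocked by two aryl groups and the C3 methyl.
- The oxolane comes from a C2-symmetric 2,2'-bioxirane. Base opens one oxirane to an allylic alkoxide with the C5–O bond kept. That alkoxide opens the other oxirane at its benzylic carbon with inversion (O1–C2 bond) and leaves the C3–OH.
- The bioxirane comes from a (1E,3E)-1,4-diaryl-2,3-dimethylbutadiene by twofold catalyst-controlled epoxidation in one flask. This key step forms both oxiranes and carries all the absolute stereochemistry.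
- The diene comes from 2,3-dimethylbutadiene and two aryl bromides by a twofold Heck arylation.
- Ring order: both oxiranes form together first, then the oxolane forms at their expense. The arenes are bought.

Assumption: aryl bromide 1 and the L-fructose-derived enantiomer of the Shi ketone (1,2:4,5-di-O-isopropylidene-β-L-erythro-2,3-hexodiulo-2,6-pyranose, otherwise made from L-sorbose) are taken as catalogue items; Ar = 4-(benzyloxy)-3-methoxyphenyl throughout.

**Step 1**
Reactants: 1 1-(benzyloxy)-4-bromo-2-methoxybenzene (ArBr, 2.2 equiv); 2 2,3-dimethylbuta-1,3-diene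
Product: 4 (1E,3E)-1,4-di-Ar-2,3-dimethylbuta-1,3-diene, via monoaryl diene 3 (not isolated)
Conditions: Pd2(dba)3 (2.5 mol %), P(t-Bu)3 (10 mol %), Cs2CO3 (2.5 equiv), 1,4-dioxane, 100 °C, sealed tube
Reagents that add atoms: none
Why: Twofold Mizoroki–Heck arylation of a 1,3-diene, as known for isoprene and aryl bromides: ArPdBr adds to the unsubstituted terminus, the π-allylpalladium intermediate loses a benzylic hydrogen to restore conjugation, and syn insertion followed by syn β-hydride elimination puts each aryl group trans to the diene chain (E).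

**Step 2 (key step)**
Reactants: 4 (1E,3E)-1,4-di-Ar-2,3-dimethylbuta-1,3-diene
Product: 6 (2R,2'R,3S,3'S)-3,3'-di-Ar-2,2'-dimethyl-2,2'-bioxirane, via vinyl epoxide 5 (not isolated)
Conditions: L-fructose-derived Shi ketone (0.6 equiv in two portions), Oxone (2KHSO5·KHSO4·K2SO4, 2.8 equiv), K2CO3, Bu4NHSO4 (cat.), Na2B4O7–Na2(EDTA) buffer (pH 10.5), MeCN–(MeO)2CH2–H2O, 0 °C, 4 h; filtration through basic Al2O3
Reagents that add atoms: potassium peroxymonosulfate, [K+].[O-]S(=O)(=O)OO
Why: Shi asymmetric epoxidation run twice in one flask makes both oxirane rings: the chiral dioxirane attacks each trisubstituted E-styrenyl alkene through the spiro transition state on the same enantioface (the D-fructose ketone gives R benzylic carbons from E-β-methylstyrene, so the L-series ketone gives S), syn oxygen transfer keeps aryl and methyl cis on each oxirane, and the second catalyst-controlled event diverts the minor enantiomer of 5 into a separable meso diastereomer, which raises the ee of 6.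

**Step 3**
Reactants: 6 (2R,2'R,3S,3'S)-3,3'-di-Ar-2,2'-dimethyl-2,2'-bioxirane
Product: 8 (2R,3S,5S)-2,5-di-Ar-3-methyl-4-methylideneoxolan-3-ol, via epoxy allylic alkoxide 7 (not isolated)
Conditions: LDA (1.1 equiv, added over 1 h), THF, 0 → 40 °C; H2O
Reagents that add atoms: none
Why: Proposed new method: LDA removes a proton from one of the two homotopic oxirane methyl groups (the only β-hydrogens) in a syn-E2 epoxide-to-allylic-alkoxide isomerisation (Crandall–Rickborn type, as in α-pinene oxide to pinocarveol) that keeps the C5–O bond, and the alkoxide then opens the remaining oxirane at its benzylic carbon (5-endo-tet, the 4-exo site being fully substituted; closest known type is the cyclisation of 4-aryl-3,4-epoxy alcohols to 2-aryloxolan-3-ols) by SN2 under cation-free basic conditions, so C2 is inverted, C3 and C5 are retained, and the S,S pair of benzylic carbons becomes the cis-2,5-diaryl pattern in which the C3–OH lies on the opposite face.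

**Step 4**
Reactants: 8 (2R,3S,5S)-2,5-di-Ar-3-methyl-4-methylideneoxolan-3-ol
Product: 10 (2R,3S,4R,5R)-2,5-bis(4-hydroxy-3-methoxyphenyl)-3,4-dimethyloxolan-3-ol, via saturated dibenzyl ether 9 (not isolated)
Conditions: H2 (1 atm), 10% Pd/C, EtOAc–EtOH, rt, stopped at full debenzylation
Reagents that add atoms: none
Why: Heterogeneous catalytic hydrogenation combined with hydrogenolysis of the aryl benzyl ethers: the 1,1-disubstituted alkene binds to palladium by the face that carries only C3–OH, C2–H and C5–H, so hydrogen enters C4 syn to the hydroxyl and the new methyl ends cis to all other carbon substituents, while any prior migration of the alkene to C4=C5 would be reduced from the same face to the same product.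

**Compound list**
1 | 1-(benzyloxy)-4-bromo-2-methoxybenzene | COc1cc(Br)ccc1OCc1ccccc1 | starting material
2 | 2,3-dimethylbuta-1,3-diene | CC(=C)C(C)=C | starting material
3 | (1E)-1-[4-(benzyloxy)-3-methoxyphenyl]-2,3-dimethylbuta-1,3-diene | COc1cc(/C=C(\C)C(C)=C)ccc1OCc1ccccc1 | intermediate
4 | (1E,3E)-1,4-bis[4-(benzyloxy)-3-methoxyphenyl]-2,3-dimethylbuta-1,3-diene | COc1cc(/C=C(\C)/C(C)=C/c2ccc(OCc3ccccc3)c(OC)c2)ccc1OCc1ccccc1 | intermediate
5 | (2S,3S)-3-[4-(benzyloxy)-3-methoxyphenyl]-2-{(1E)-1-[4-(benzyloxy)-3-methoxyphenyl]prop-1-en-2-yl}-2-methyloxirane | COc1cc([C@@H]2O[C@@]2(C)/C(C)=C/c3ccc(OCc4ccccc4)c(OC)c3)ccc1OCc1ccccc1 | intermediate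
6 | (2R,2'R,3S,3'S)-3,3'-bis[4-(benzyloxy)-3-methoxyphenyl]-2,2'-dimethyl-2,2'-bioxirane | COc1cc([C@@H]2O[C@@]2(C)[C@]3(C)O[C@H]3c4ccc(OCc5ccccc5)c(OC)c4)ccc1OCc1ccccc1 | intermediate
7 | (1S)-1-[4-(benzyloxy)-3-methoxyphenyl]-2-{(2S,3S)-3-[4-(benzyloxy)-3-methoxyphenyl]-2-methyloxiran-2-yl}prop-2-en-1-ol (present in step 3 as its lithium alkoxide) | COc1cc([C@@H]2O[C@@]2(C)C(=C)[C@@H](O)c3ccc(OCc4ccccc4)c(OC)c3)ccc1OCc1ccccc1 | intermediate
8 | (2R,3S,5S)-2,5-bis[4-(benzyloxy)-3-methoxyphenyl]-3-methyl-4-methylideneoxolan-3-ol | COc1cc([C@H]2O[C@@H](c3ccc(OCc4ccccc4)c(OC)c3)C(=C)[C@]2(C)O)ccc1OCc1ccccc1 | intermediate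
9 | (2R,3S,4R,5R)-2,5-bis[4-(benzyloxy)-3-methoxyphenyl]-3,4-dimethyloxolan-3-ol | COc1cc([C@H]2O[C@@H](c3ccc(OCc4ccccc4)c(OC)c3)[C@@H](C)[C@]2(C)O)ccc1OCc1ccccc1 | intermediate
10 | (2R,3S,4R,5R)-2,5-bis(4-hydroxy-3-methoxyphenyl)-3,4-dimethyloxolan-3-ol (all four carbon substituents cis, OH on the other face) | COc1cc([C@H]2O[C@@H](c3ccc(O)c(OC)c3)[C@@H](C)[C@]2(C)O)ccc1O | target

**Total step count:** 4. **Longest linear sequence:** 4.

**Steps most likely to fail**

Step 3 is the most likely to fail. The anionic relay may stall at 7, run on to the bis-allylic diol, or close sluggishly. The fallback sets out from 5, isolated by stopping the epoxidation at one equivalent of oxidant, and comes back at 9. Vinyl epoxide 5 is reduced with Pd2(dba)3·CHCl3, PBu3 and HCO2H–Et3N (formate hydrogenolysis of an alkenyl oxirane). Palladium ionises the tertiary allylic C–O bond with inversion and hands hydride to that same carbon from its own face, so H replaces O with net inversion. This gives (1R,2S,3E)-1,4-bis[4-(benzyloxy)-3-methoxyphenyl]-2,3-dimethylbut-3-en-1-ol F1. Epoxidation of F1 with the same ketone gives (1R,2R)-1-[4-(benzyloxy)-3-methoxyphenyl]-2-{(2S,3S)-3-[4-(benzyloxy)-3-methoxyphenyl]-2-methyloxiran-2-yl}propan-1-ol F2. Its benzylic hydroxyl opens the oxirane 5-endo at the benzylic carbon with inversion to give 9, which needs only the debenzylation part of step 4. C4 then comes from stereospecific hydride delivery and not from alkene hydrogenation.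

Step 2 is the second risk. The first oxirane deactivates and shields the remaining alkene, and the electron-rich bis-epoxide may not survive the aqueous medium. The fallback sets out from 5 and comes back at 8, working sequentially instead of in two directions. LDA isomerises 5 to (1S,3E)-1,4-bis[4-(benzyloxy)-3-methoxyphenyl]-3-methyl-2-methylidenebut-3-en-1-ol F3. The same ketone then epoxidises the trisubstituted styrenyl alkene of F3 in preference to the 1,1-disubstituted one, giving 7 as the free alcohol. Compound 7 is trapped at once by ring closure to 8, in the carbonate buffer or after deprotonation with NaH. No bis-epoxide ever accumulates.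

Step 1 is the third risk. The twofold Heck reaction may stop at 3 or give regioisomer and E/Z mixtures. The fallback sets out from 1 and comes back at 4, building each half as a defined alkenyl metal.
- Coupling of 1 with 1-propynylmagnesium bromide (PdCl2(dppf), THF, 60 °C) gives 1-(benzyloxy)-2-methoxy-4-(prop-1-yn-1-yl)benzene F4.
- Copper-catalysed syn-hydroboration (CuCl, NaOt-Bu, Xantphos, B2pin2, MeOH) places boron distal to the aryl group and gives 2-{(Z)-1-[4-(benzyloxy)-3-methoxyphenyl]prop-1-en-2-yl}-4,4,5,5-tetramethyl-1,3,2-dioxaborolane F5.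
- Oxidative homocoupling of F5 (Pd(OAc)2, K2CO3, O2, MeOH–H2O) proceeds with retention of alkene geometry and delivers 4.

**Further compounds**
F1 | step 3 | (1R,2S,3E)-1,4-bis[4-(benzyloxy)-3-methoxyphenyl]-2,3-dimethylbut-3-en-1-ol | O[C@@H](c1ccc(OCc2ccccc2)c(OC)c1)[C@@H](C)/C(C)=C/c1ccc(OCc2ccccc2)c(OC)c1
F2 | step 3 | (1R,2R)-1-[4-(benzyloxy)-3-methoxyphenyl]-2-{(2S,3S)-3-[4-(benzyloxy)-3-methoxyphenyl]-2-methyloxiran-2-yl}propan-1-ol | O[C@@H](c1ccc(OCc2ccccc2)c(OC)c1)[C@@H](C)[C@]1(C)O[C@H]1c1ccc(OCc2ccccc2)c(OC)c1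
F3 | step 2 | (1S,3E)-1,4-bis[4-(benzyloxy)-3-methoxyphenyl]-3-methyl-2-methylidenebut-3-en-1-ol | COc1cc(/C=C(\C)C(=C)[C@@H](O)c2ccc(OCc3ccccc3)c(OC)c2)ccc1OCc1ccccc1
F4 | step 1 | 1-(benzyloxy)-2-methoxy-4-(prop-1-yn-1-yl)benzene | CC#Cc1ccc(OCc2ccccc2)c(OC)c1
F5 | step 1 | 2-{(Z)-1-[4-(benzyloxy)-3-methoxyphenyl]prop-1-en-2-yl}-4,4,5,5-tetramethyl-1,3,2-dioxaborolane | COc1cc(/C=C(\C)B2OC(C)(C)C(C)(C)O2)ccc1OCc1ccccc1
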